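**Retrosynthetic overview**
1. Target 12 comes from tris-silyl ether 11 by one global desilylation; O4, O5 and O4' are all carried as silyl ethers.
2. 11 comes from salicylaldehyde silyl ether 8 and styrene 9: ring C is made last, in one catalytic asymmetric oxa-[4+2] event that forms C3–C4 and O1–C2 and both stereocentres while the triethylsilyl group is relayed from O1 to the C4 oxygen.
3. Enabling feature: in ring A the carbinol carbon C4 sits on C4a, next to the O1-bearing C8a, so the salicylaldehyde is a latent 1-oxadiene O1=C8a–C4a=C4 (a 4-silyloxy o-quinone methide). The peri C5 oxygen, kept as a bulky silyl ether, forces the C4 oxygen axial and so gives the 2,4-trans relationship.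
4. 8 comes from 2,4,6-trihydroxybenzaldehyde 1 by 4-O-methylation, 1,1-dimethylpropargyl ether formation, semi-hydrogenation and aromatic Claisen rearrangement, which puts the prenyl group on C8 and frees the O1 phenol in the same step.
5. Ring order: rings A and B are bought (1 and 9); ring C closes in step 6.

Key step: step 6

Assumption: the sense of induction of the confined chiral anion in step 6 cannot be predicted with certainty; the (S,S)-catalyst is written, and its mirror image would be used if it favours the (2R,4S) series.

Step 1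
Reactants: 1 2,4,6-trihydroxybenzaldehyde
Product: 2 2,6-dihydroxy-4-methoxybenzaldehyde
Conditions: Me2SO4 (1.0 equiv), K2CO3 (1.0 equiv), acetone, 0 °C to rt
Reagents that add atoms: dimethyl sulfate, COS(=O)(=O)OC
Why: The 4-OH, para to the formyl group and not hydrogen-bonded, is the most acidic and least hindered phenol, so one equivalent of base and electrophile should give selective Williamson-type O-methylation.

Step 2
Reactants: 2 2,6-dihydroxy-4-methoxybenzaldehyde; 3 3-chloro-3-methylbut-1-yne
Product: 4 2-hydroxy-4-methoxy-6-[(2-methylbut-3-yn-2-yl)oxy]benzaldehyde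
Conditions: 3 (1.1 equiv), DBU, CuCl2 (1 mol%), MeCN, 0 °C
Reagents that add atoms: none
Why: Copper-catalysed propargylic etherification of a phenoxide with the tertiary chloride should stop at the mono-ether, because the remaining OH is then locked in a hydrogen bond to the formyl group.

Step 3
Reactants: 4 2-hydroxy-4-methoxy-6-[(2-methylbut-3-yn-2-yl)oxy]benzaldehyde
Product: 5 4-methoxy-2-[(2-methylbut-3-yn-2-yl)oxy]-6-(triisopropylsilyloxy)benzaldehyde
Conditions: TIPSOTf, 2,6-lutidine, CH2Cl2, 0 °C
Reagents that add atoms: triisopropylsilyl trifluoromethanesulfonate, CC(C)[Si](C(C)C)(C(C)C)OS(=O)(=O)C(F)(F)F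
Why: Silyl triflate O-silylation overcomes the chelation of the ortho-formyl phenol and installs the bulky group on the future O5 that later steers the key step.

Step 4
Reactants: 5 4-methoxy-2-[(2-methylbut-3-yn-2-yl)oxy]-6-(triisopropylsilyloxy)benzaldehyde
Product: 7 2-hydroxy-4-methoxy-3-(3-methylbut-2-en-1-yl)-6-(triisopropylsilyloxy)benzaldehyde, via 1,1-dimethylallyl aryl ether 6 (not isolated)
Conditions: H2 (1 atm), Pd/CaCO3 poisoned with Pb(OAc)2 (Lindlar catalyst), quinoline, toluene, rt; filtered, then 110 °C
Reagents that add atoms: none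
Why: Lindlar semi-hydrogenation stops at the 1,1-dimethylallyl ether, which should undergo aromatic Claisen ([3,3]) rearrangement to the only free ortho carbon, placing the prenyl group between the new phenol and the methoxy group and unveiling the oxygen that becomes O1.

Step 5
Reactants: 7 2-hydroxy-4-methoxy-3-(3-methylbut-2-en-1-yl)-6-(triisopropylsilyloxy)benzaldehyde
Product: 8 4-methoxy-3-(3-methylbut-2-en-1-yl)-2-(triethylsilyloxy)-6-(triisopropylsilyloxy)benzaldehyde
Conditions: TESOTf, 2,6-lutidine, CH2Cl2, –78 to 0 °C
Reagents that add atoms: triethylsilyl trifluoromethanesulfonate, CC[Si](CC)(CC)OS(=O)(=O)C(F)(F)F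
Why: Standard silyl ether formation with a silyl triflate silylates the chelated phenol and provides the transferable silyl group for the key step.

Step 6
Reactants: 8 4-methoxy-3-(3-methylbut-2-en-1-yl)-2-(triethylsilyloxy)-6-(triisopropylsilyloxy)benzaldehyde; 9 4-(tert-butyldimethylsilyloxy)styrene
Product: 11 (2S,4R)-2-[4-(tert-butyldimethylsilyloxy)phenyl]-7-methoxy-8-(3-methylbut-2-en-1-yl)-4-(triethylsilyloxy)-5-(triisopropylsilyloxy)chromane, via silyl oxocarbenium ion 10 (not isolated)
Conditions: 9 (2 equiv), (S,S)-IDPi (BINOL-derived N-triflyl imidodiphosphorimidate, 3 mol%), toluene, –60 °C; Et3N quench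
Reagents that add atoms: none
Why: Proposed new method: the silylated imidodiphosphorimidate (formed from the acid and a trace of 8 by protodesilylation) transfers Et3Si+ to the formyl oxygen to give oxocarbenium ion 10 paired with the confined chiral anion, which is the O-silylated form of the 4-silyloxy o-quinone methide O1=C8a–C4a=C4; the terminal CH2 of the electron-rich styrene 9 then adds to C4 and the resulting benzylic cation at C2 is captured at once by the ortho silyl ether oxygen O1, whose Et3Si+ is handed back to the anion, so that the silyl group is relayed from O1 to O4 without by-product (asynchronous inverse-demand oxa-[4+2]). The closest known reaction types are the confined-acid-catalysed asymmetric [4+2] cycloadditions of 4-alkoxy o-quinone methides generated from salicylaldehydes and alcohols, silylium-type imidodiphosphorimidate catalysis of Mukaiyama, Hosomi–Sakurai and hetero-Diels–Alder additions to aldehydes, and the Sc(OTf)3-mediated three-component coupling of salicylaldehydes, orthoformate and alkenes to 4-alkoxychromans. Ring C is closed stepwise within one ion pair, by intermolecular C3–C4 bond formation followed by a six-membered closure in which O1 captures the benzylic C2 cation (6-endo with respect to the former styrene double bond) through a chair-like array. C4 is set in the C–C bond-forming event by the chiral anion, which shields one face of the planar oxocarbenium ion, and C2 follows from C4 because in the chair-like closure the aryl group is equatorial while the C4 silyloxy group is forced axial by peri (A1,3) strain with the C5 triisopropylsilyloxy group, which should give the 2,4-trans (2S,4R) isomer. The step needs regioselectivity (C3 to C4 and O1 to C2, secured by the polarity of the partners, and O1 in place of O5, secured by the much smaller and more labile triethylsilyl ether) and chemoselectivity against styrene oligomerisation and ionisation of the product at C4, which low temperature, the higher Lewis basicity of the aldehyde and the amine quench should secure.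

Step 7
Reactants: 11 (2S,4R)-2-[4-(tert-butyldimethylsilyloxy)phenyl]-7-methoxy-8-(3-methylbut-2-en-1-yl)-4-(triethylsilyloxy)-5-(triisopropylsilyloxy)chromane
Product: 12 (2S,4R)-2-(4-hydroxyphenyl)-7-methoxy-8-(3-methylbut-2-en-1-yl)chromane-4,5-diol (4,5,4'-trihydroxy-7-methoxy-8-prenylflavan)
Conditions: TBAF/AcOH (1:1, 4 equiv), THF, 0 °C
Reagents that add atoms: none
Why: Buffered fluoride-mediated Si–O cleavage (global desilylation) should remove the alkyl and both aryl silyl ethers without touching the C4–O or C2–O bonds, so the (2S,4R) configuration is retained.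

**Compound list**
1 | 2,4,6-trihydroxybenzaldehyde | O=Cc1c(O)cc(O)cc1O | starting material
2 | 2,6-dihydroxy-4-methoxybenzaldehyde | COc1cc(O)c(C=O)c(O)c1 | intermediate
3 | 3-chloro-3-methylbut-1-yne | C#CC(C)(C)Cl | starting material
4 | 2-hydroxy-4-methoxy-6-[(2-methylbut-3-yn-2-yl)oxy]benzaldehyde | COc1cc(O)c(C=O)c(OC(C)(C)C#C)c1 | intermediate
5 | 4-methoxy-2-[(2-methylbut-3-yn-2-yl)oxy]-6-(triisopropylsilyloxy)benzaldehyde | COc1cc(O[Si](C(C)C)(C(C)C)C(C)C)c(C=O)c(OC(C)(C)C#C)c1 | intermediate
6 | 4-methoxy-2-[(2-methylbut-3-en-2-yl)oxy]-6-(triisopropylsilyloxy)benzaldehyde (1,1-dimethylallyl aryl ether) | COc1cc(O[Si](C(C)C)(C(C)C)C(C)C)c(C=O)c(OC(C)(C)C=C)c1 | intermediate (not isolated)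
7 | 2-hydroxy-4-methoxy-3-(3-methylbut-2-en-1-yl)-6-(triisopropylsilyloxy)benzaldehyde | COc1cc(O[Si](C(C)C)(C(C)C)C(C)C)c(C=O)c(O)c1CC=C(C)C | intermediate
8 | 4-methoxy-3-(3-methylbut-2-en-1-yl)-2-(triethylsilyloxy)-6-(triisopropylsilyloxy)benzaldehyde | COc1cc(O[Si](C(C)C)(C(C)C)C(C)C)c(C=O)c(O[Si](CC)(CC)CC)c1CC=C(C)C | intermediate
9 | 4-(tert-butyldimethylsilyloxy)styrene | C=Cc1ccc(O[Si](C)(C)C(C)(C)C)cc1 | starting material
10 | O-triethylsilyl oxocarbenium ion of 8 (cation of the ion pair with the chiral imidodiphosphorimidate anion) | COc1cc(O[Si](C(C)C)(C(C)C)C(C)C)c(C=[O+][Si](CC)(CC)CC)c(O[Si](CC)(CC)CC)c1CC=C(C)C | intermediate (not isolated)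
11 | (2S,4R)-2-[4-(tert-butyldimethylsilyloxy)phenyl]-7-methoxy-8-(3-methylbut-2-en-1-yl)-4-(triethylsilyloxy)-5-(triisopropylsilyloxy)chromane (2,4-trans) | COc1cc(O[Si](C(C)C)(C(C)C)C(C)C)c2c(c1CC=C(C)C)O[C@H](c1ccc(O[Si](C)(C)C(C)(C)C)cc1)C[C@H]2O[Si](CC)(CC)CC | intermediate
12 | (2S,4R)-2-(4-hydroxyphenyl)-7-methoxy-8-(3-methylbut-2-en-1-yl)chromane-4,5-diol (2,4-trans) | COc1cc(O)c2c(c1CC=C(C)C)O[C@H](c1ccc(O)cc1)C[C@H]2O | target

**Step count and risks**
Total step count: 7. Longest linear sequence: 7 steps (1 to 12).

Steps most likely to fail: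

Step 6. The chiral anion may give poor enantiofacial control, the silylated catalyst may ionise the C4 silyl ether of the product (erosion to a flav-3-ene), or the styrene may oligomerise. The fallback uses known chemistry and makes the two bonds one after the other. It sets out from 8. A diisopinocampheylboron enolate aldol addition of commercial 4'-(tert-butyldimethylsilyloxy)acetophenone (Ipc2BCl antipode that delivers the 3R adduct, Et3N, Et2O, –78 °C; H2O2 at pH 7) should give β-hydroxy ketone F1. Reagent-controlled CBS reduction ((S)-Me-CBS oxazaborolidine, BH3·SMe2, THF, –20 °C) should give anti-1,3-diol F2, the syn diol from the minor aldol enantiomer being removed by chromatography. Brief K2CO3/MeOH at 0 °C should cleave only the aryl triethylsilyl ether to phenol diol F3. Mitsunobu cyclisation (PPh3, DIAD, THF, 0 °C), in which the phenol displaces the less hindered 4-silyloxybenzylic carbinol with inversion, should give flavan-4-ol bis-silyl ether F4. F4 comes back to the route at 12 under the conditions of step 7.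

Step 7. The hindered C5 aryl triisopropylsilyl ether may be cleaved only slowly, and during the long exposure to fluoride and acetic acid the very electron-rich benzylic C4–O bond may ionise, so that C4 is epimerised or lost by elimination. The fallback replaces the single fluoride treatment by two cleavage events of different type. It sets out from 11. Carbonate-mediated, aryl-selective desilylation (Cs2CO3, DMF/H2O 10:1, rt to 40 °C), a known way to cleave phenol silyl ethers beside alkyl silyl ethers, should remove both aryl silyl groups under acid-free conditions while O4 stays silylated, giving 4-O-triethylsilyl diphenol F5. Should the triethylsilyl group migrate to the neighbouring 5-phenoxide and be lost there, the material is 12 already. The alkyl triethylsilyl ether of F5, the most labile of the three silyl groups, would then be cleaved by a short treatment with TBAF/AcOH (1:1) in THF at –20 °C. The sequence comes back to the route at 12.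

Step 2. Etherification of the hydrogen-bonded ortho-formyl phenol with the tertiary propargylic electrophile may be sluggish or run on to the bis-ether. The fallback changes to palladium allylation and sets out from 2. Tsuji–Trost O-allylation (Pd(PPh3)4, THF, 0 °C) with tert-butyl 2-methylbut-3-en-2-yl carbonate F6 (from 2-methylbut-3-en-2-ol, n-BuLi and Boc2O) should give the branched 1,1-dimethylallyl ether F7 directly. TIPSOTf/2,6-lutidine then gives 6, where the sequence comes back to the route at the thermal Claisen part of step 4; 4 and 5 are bypassed.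

**Further compounds**
F1 | step 6 | (3R)-1-[4-(tert-butyldimethylsilyloxy)phenyl]-3-hydroxy-3-[4-methoxy-3-(3-methylbut-2-en-1-yl)-2-(triethylsilyloxy)-6-(triisopropylsilyloxy)phenyl]propan-1-one | COc1cc(O[Si](C(C)C)(C(C)C)C(C)C)c([C@H](O)CC(=O)c2ccc(O[Si](C)(C)C(C)(C)C)cc2)c(O[Si](CC)(CC)CC)c1CC=C(C)C
F2 | step 6 | (1R,3R)-1-[4-(tert-butyldimethylsilyloxy)phenyl]-3-[4-methoxy-3-(3-methylbut-2-en-1-yl)-2-(triethylsilyloxy)-6-(triisopropylsilyloxy)phenyl]propane-1,3-diol (anti) | COc1cc(O[Si](C(C)C)(C(C)C)C(C)C)c([C@H](O)C[C@@H](O)c2ccc(O[Si](C)(C)C(C)(C)C)cc2)c(O[Si](CC)(CC)CC)c1CC=C(C)C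
F3 | step 6 | (1R,3R)-1-[4-(tert-butyldimethylsilyloxy)phenyl]-3-[2-hydroxy-4-methoxy-3-(3-methylbut-2-en-1-yl)-6-(triisopropylsilyloxy)phenyl]propane-1,3-diol | COc1cc(O[Si](C(C)C)(C(C)C)C(C)C)c([C@H](O)C[C@@H](O)c2ccc(O[Si](C)(C)C(C)(C)C)cc2)c(O)c1CC=C(C)C
F4 | step 6 | (2S,4R)-2-[4-(tert-butyldimethylsilyloxy)phenyl]-7-methoxy-8-(3-methylbut-2-en-1-yl)-5-(triisopropylsilyloxy)chroman-4-ol | COc1cc(O[Si](C(C)C)(C(C)C)C(C)C)c2c(c1CC=C(C)C)O[C@H](c1ccc(O[Si](C)(C)C(C)(C)C)cc1)C[C@H]2O
F5 | step 7 | (2S,4R)-2-(4-hydroxyphenyl)-7-methoxy-8-(3-methylbut-2-en-1-yl)-4-(triethylsilyloxy)chroman-5-ol | COc1cc(O)c2c(c1CC=C(C)C)O[C@H](c1ccc(O)cc1)C[C@H]2O[Si](CC)(CC)CC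
F6 | step 2 | tert-butyl 2-methylbut-3-en-2-yl carbonate | CC(C)(C)OC(=O)OC(C)(C)C=C
F7 | step 2 | 2-hydroxy-4-methoxy-6-[(2-methylbut-3-en-2-yl)oxy]benzaldehyde | COc1cc(O)c(C=O)c(OC(C)(C)C=C)c1
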